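The target is a guaiane: cyclopentane ring (C1–C5) fused to cycloheptanone ring (C1, C5–C10). Its C6 ketone, C5–H and exocyclic C4=C15 alkene form a β,γ-unsaturated ketone, the retron of a Conia-ene reaction, so the five-membered ring is closed last at C4–C5. A fully oxygenated cycloheptanone carrying a but-3-ynyl chain on C1 is made from (S)-carvone by one-carbon ring expansion; its C5=C6 silyl enol ether attacks the gold-activated alkyne 5-exo-dig, creating the C4–C5 bond, the ring and the methylene group in one operation. The cis ring fusion this gives is then inverted at C5 by kinetic protonation of the dienolate.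

Key step: step 13

Remark: the guaiane locants of the target (C1–C10, C15) are used for all seven-membered-ring intermediates from 12 on and in all Why lines; C1 is the carbinol carbon that carries the side chain, C6 the ketone carbon, C7 the isopropyl carbon, C9 the ester carbon and C10 the methyl carbinol carbon.

Step 1
Reactants: 1 (S)-(+)-carvone
Product: 2 (5S)-2-methyl-5-(propan-2-yl)cyclohex-2-en-1-one
Conditions: H2 (1 atm), RhCl(PPh3)3 (cat.), benzene, rt
Reagents that add atoms: none
Why: Homogeneous hydrogenation with RhCl(PPh3)3 should reduce only the unhindered 1,1-disubstituted isopropenyl alkene and leave the trisubstituted enone and the stereocentre (future C7) untouched.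

Step 2
Reactants: 2 (5S)-2-methyl-5-(propan-2-yl)cyclohex-2-en-1-one
Product: 3 kinetic trimethylsilyl dienol ether of 2
Conditions: LiN(iPr)2, THF, −78 °C; Me3SiCl, Et3N, −78 °C → rt
Reagents that add atoms: chlorotrimethylsilane, C[Si](C)(C)Cl
Why: Kinetic deprotonation at the α'-methylene and O-silylation should give the cross-conjugated silyl dienol ether needed for the Ito–Saegusa ring expansion, without touching the stereocentre.

Step 3
Reactants: 3 kinetic trimethylsilyl dienol ether of 2
Product: 4 1-(trimethylsilyloxy)bicyclo[4.1.0]hept-2-ene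
Conditions: Et2Zn, CH2I2, toluene, 0 °C → rt
Reagents that add atoms: diiodomethane, ICI
Why: Furukawa-modified Simmons–Smith cyclopropanation is selective for the electron-rich silyl enol ether double bond and should occur anti to the adjacent isopropyl group, although both cyclopropane diastereomers converge in step 4.

Step 4
Reactants: 4 1-(trimethylsilyloxy)bicyclo[4.1.0]hept-2-ene
Product: 6 (5R)-2-methyl-5-(propan-2-yl)cyclohepta-2,6-dien-1-one, via β-chloro ketone 5 (not isolated)
Conditions: FeCl3 (2.5 equiv), DMF, 0 °C → rt; then NaOAc, MeOH, reflux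
Reagents that add atoms: none
Why: Ito–Saegusa ring expansion: FeCl3 oxidises the silyloxycyclopropane, the internal bond opens to a β-keto radical that is chlorinated to 5, and NaOAc eliminates HCl, so one carbon (future C5) is inserted between the carbonyl carbon (future C1) and the former α'-carbon (future C6).

Step 5
Reactants: 6 (5R)-2-methyl-5-(propan-2-yl)cyclohepta-2,6-dien-1-one
Product: 8 (5R,6S)-6-hydroxy-2-methyl-5-(propan-2-yl)cyclohept-2-en-1-one, via β-boryl ketone 7 (not isolated)
Conditions: B2pin2 (1.1 equiv), CuCl (5 mol %), DPEphos, NaOtBu (10 mol %), MeOH, THF, rt; then 30 % H2O2, pH 7 phosphate buffer, 0 °C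
Reagents that add atoms: hydrogen peroxide, OO
Why: Copper-catalysed conjugate borylation should attack the α-unsubstituted enone rather than the α-methyl enone, anti to the neighbouring isopropyl group, and stereoretentive oxidation of the C–B bond gives the trans β-hydroxy ketone that carries the future C6 oxygen.

Step 6
Reactants: 8 (5R,6S)-6-hydroxy-2-methyl-5-(propan-2-yl)cyclohept-2-en-1-one; 9 (4-bromobut-1-yn-1-yl)trimethylsilane
Product: 11 (1R,5R,6S)-2-methyl-5-(propan-2-yl)-1-[4-(trimethylsilyl)but-3-yn-1-yl]cyclohept-2-ene-1,6-diol, via Grignard reagent 10 (not isolated)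
Conditions: 9, Mg, THF, rt (gives 10, 3.5 equiv); add 8, THF, −78 → 0 °C; aq NH4Cl
Reagents that add atoms: none
Why: 1,2-Grignard addition to the enone carbonyl (one equivalent is spent on the hydroxyl) should occur anti to the β'-magnesium alkoxide, as nucleophiles add anti to the C5 substituent of carvone, which sets C1 with its hydroxyl cis to the C6 oxygen and trans to the isopropyl group.

Step 7
Reactants: 11 (1R,5R,6S)-2-methyl-5-(propan-2-yl)-1-[4-(trimethylsilyl)but-3-yn-1-yl]cyclohept-2-ene-1,6-diol
Product: 12 9,10-epoxy-1,6-diol (epoxide cis to the C1 hydroxyl)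
Conditions: VO(acac)2 (5 mol %), tBuOOH (1.5 equiv, in decane), CH2Cl2, 0 °C → rt
Reagents that add atoms: tert-butyl hydroperoxide, CC(C)(C)OO
Why: Hydroxyl-directed vanadium-catalysed epoxidation of the tertiary allylic alcohol should deliver oxygen to the C9=C10 alkene syn to the C1 hydroxyl (the cis sense known for cyclohept-2-enols), which fixes C10, while the alkyne is inert.

Step 8
Reactants: 12 9,10-epoxy-1,6-diol; 13 angelic acid
Product: 14 C9 angelate 1,6,10-triol
Conditions: 13 (3 equiv), Ti(OiPr)4 (2 equiv), CH2Cl2, rt → 40 °C; aq tartaric acid work-up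
Reagents that add atoms: none
Why: Titanium-mediated C3-selective opening of a 2,3-epoxy alcohol by a carboxylic acid should attack the secondary C9 with inversion, so the angelate is installed trans to the retained C10 hydroxyl without any base that could isomerise it to the tiglate.

Step 9
Reactants: 14 C9 angelate 1,6,10-triol
Product: 15 C6 ketone 1,10-diol
Conditions: SO3·pyridine, DMSO, iPr2NEt, CH2Cl2, 0 °C
Reagents that add atoms: none
Why: Parikh–Doering oxidation should convert the only secondary alcohol (C6) into the ketone without cleaving the tertiary 1,2-diol or epimerising C7.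

Step 10
Reactants: 15 C6 ketone 1,10-diol
Product: 16 1,10-bis(triethylsilyl) ether of 15
Conditions: Et3SiOTf (5 equiv), 2,6-lutidine, CH2Cl2, −78 → 0 °C
Reagents that add atoms: triethylsilyl trifluoromethanesulfonate, CC[Si](CC)(CC)OS(=O)(=O)C(F)(F)F
Why: Silylation of both tertiary hydroxyls with the silyl triflate blocks the C1 oxygen, which would otherwise add to the gold-activated alkyne (5-exo) and, as its alkoxide, would direct enolisation away from C5.

Step 11
Reactants: 16 1,10-bis(triethylsilyl) ether of 15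
Product: 17 C5=C6 tert-butyldimethylsilyl enol ether
Conditions: LiN(SiMe3)2 (1.3 equiv), THF, −78 °C; tBuMe2SiOTf, −78 °C; Et3N, aq NaHCO3
Reagents that add atoms: tert-butyldimethylsilyl trifluoromethanesulfonate, CC(C)(C)[Si](C)(C)OS(=O)(=O)C(F)(F)F
Why: Kinetic deprotonation at the C5 methylene (C7 is a hindered isopropyl-bearing methine and the silylated alkyne has no acidic hydrogen) followed by O-silylation should give the C5=C6 silyl enol ether regioselectively.

Step 12
Reactants: 17 C5=C6 tert-butyldimethylsilyl enol ether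
Product: 18 terminal alkyne silyl enol ether
Conditions: K2CO3, MeOH/THF, 0 °C
Reagents that add atoms: none
Why: Mild base-catalysed methanolysis should cleave only the C(sp)–Si bond, while the hindered silyl enol ether, the triethylsilyl ethers and the angelate survive at 0 °C.

Step 13
Reactants: 18 terminal alkyne silyl enol ether
Product: 19 cis-fused 5-epi guaiane ketone (bis-silyl ether)
Conditions: (Ph3P)AuCl (10 mol %), AgBF4 (10 mol %), CH2Cl2/MeOH 10:1, rt → 40 °C
Reagents that add atoms: none
Why: The cationic Ph3PAu+ fragment coordinates the terminal alkyne and the C5 terminus of the silyl enol ether attacks the internal carbon C4 anti to gold; methanol then removes the silyl group from the oxocarbenium ion and protodeaurates the vinylgold at C15. The closest known reaction is the gold-catalysed carbocyclisation of silyl enol ethers with alkynes (a Conia-ene variant), which converts 3-(but-3-ynyl)cycloalkanone enol ethers into cis-fused methylenecyclopentane-annulated ketones. The cyclopentane closes in the 5-exo-dig mode. C5 is the only new stereocentre and is controlled by the tether: C4 must bond to the enol ether face that carries C2 on C1, so H-5 ends syn to the C1 oxygen (cis ring fusion, the C5 epimer of the target). The step needs C-attack in the 5-exo mode rather than 6-endo closure or attack by oxygen, which the terminal alkyne, the three-atom tether and the silylated C1 and C10 hydroxyls secure, and it needs the C5 rather than the C7 enol ether, which step 11 secures.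

Step 14
Reactants: 19 cis-fused 5-epi guaiane ketone (bis-silyl ether)
Product: 22 (1R,5S,7R,9R,10S)-1,10-dihydroxy-6-oxoguai-4(15)-en-9-yl angelate, via potassium dienolate 20 (not isolated), via trans-fused bis-silyl ether 21 (not isolated)
Conditions: KOtBu (1.1 equiv), THF, −78 °C; AcOH, −78 °C; then HF·pyridine, pyridine, THF, 0 °C → rt
Reagents that add atoms: none
Why: KOtBu should remove only the doubly activated H-5 (α to the ketone and allylic), the dienolate should be protonated kinetically at the α-carbon (deconjugative protonation) from the face opposite the two triethylsilyloxy groups to give the trans ring fusion without moving the exocyclic alkene into conjugation, and HF·pyridine then cleaves both silyl ethers.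

Compound list

1 | (S)-(+)-carvone, (5S)-2-methyl-5-(prop-1-en-2-yl)cyclohex-2-en-1-one | CC1=CC[C@@H](CC1=O)C(C)=C | starting material
2 | (5S)-2-methyl-5-(propan-2-yl)cyclohex-2-en-1-one | CC1=CC[C@@H](CC1=O)C(C)C | intermediate
3 | trimethyl{[(3R)-6-methyl-3-(propan-2-yl)cyclohexa-1,5-dien-1-yl]oxy}silane | CC1=CC[C@@H](C=C1O[Si](C)(C)C)C(C)C | intermediate
4 | trimethyl{[(1S,5R,6R)-2-methyl-5-(propan-2-yl)bicyclo[4.1.0]hept-2-en-1-yl]oxy}silane (cyclopropane CH2 anti to isopropyl) | CC1=CC[C@H](C(C)C)[C@H]2C[C@@]12O[Si](C)(C)C | intermediate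
5 | (5R)-6-chloro-2-methyl-5-(propan-2-yl)cyclohept-2-en-1-one (both C6 epimers, not isolated) | CC1=CC[C@H](C(C)C)C(Cl)CC1=O | intermediate
6 | (5R)-2-methyl-5-(propan-2-yl)cyclohepta-2,6-dien-1-one | CC1=CC[C@H](C(C)C)C=CC1=O | intermediate
7 | (5S,6S)-2-methyl-5-(propan-2-yl)-6-(4,4,5,5-tetramethyl-1,3,2-dioxaborolan-2-yl)cyclohept-2-en-1-one (boron trans to isopropyl, not isolated) | O=C1C[C@H](B2OC(C)(C)C(C)(C)O2)[C@@H](C(C)C)CC=C1C | intermediate
8 | (5R,6S)-6-hydroxy-2-methyl-5-(propan-2-yl)cyclohept-2-en-1-one | O=C1C[C@H](O)[C@@H](C(C)C)CC=C1C | intermediate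
9 | (4-bromobut-1-yn-1-yl)trimethylsilane | C[Si](C)(C)C#CCCBr | starting material
10 | [4-(trimethylsilyl)but-3-yn-1-yl]magnesium bromide (not isolated) | C[Si](C)(C)C#CCC[Mg]Br | intermediate
11 | (1R,5R,6S)-2-methyl-5-(propan-2-yl)-1-[4-(trimethylsilyl)but-3-yn-1-yl]cyclohept-2-ene-1,6-diol | C[Si](C)(C)C#CCC[C@@]1(O)C[C@H](O)[C@@H](C(C)C)CC=C1C | intermediate
12 | (1R,6S,7R,9S,10S)-9,10-epoxy-10-methyl-7-(propan-2-yl)-1-[4-(trimethylsilyl)but-3-yn-1-yl]cycloheptane-1,6-diol (epoxide oxygen cis to the C1 hydroxyl) | C[Si](C)(C)C#CCC[C@@]1(O)C[C@H](O)[C@@H](C(C)C)C[C@@H]2O[C@]12C | intermediate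
13 | angelic acid, (2Z)-2-methylbut-2-enoic acid | C/C=C(/C)C(=O)O | starting material
14 | (1R,6S,7R,9R,10S)-1,6,10-trihydroxy-10-methyl-7-(propan-2-yl)-1-[4-(trimethylsilyl)but-3-yn-1-yl]cycloheptan-9-yl (2Z)-2-methylbut-2-enoate | C[Si](C)(C)C#CCC[C@@]1(O)C[C@H](O)[C@@H](C(C)C)C[C@@H](OC(=O)/C(C)=C\C)[C@]1(C)O | intermediate
15 | (1R,7R,9R,10S)-1,10-dihydroxy-10-methyl-6-oxo-7-(propan-2-yl)-1-[4-(trimethylsilyl)but-3-yn-1-yl]cycloheptan-9-yl (2Z)-2-methylbut-2-enoate | C[Si](C)(C)C#CCC[C@@]1(O)CC(=O)[C@@H](C(C)C)C[C@@H](OC(=O)/C(C)=C\C)[C@]1(C)O | intermediate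
16 | 1,10-bis(triethylsilyl) ether of 15, (1R,7R,9R,10S) | C[Si](C)(C)C#CCC[C@@]1(O[Si](CC)(CC)CC)CC(=O)[C@@H](C(C)C)C[C@@H](OC(=O)/C(C)=C\C)[C@]1(C)O[Si](CC)(CC)CC | intermediate
17 | C5=C6 tert-butyldimethylsilyl enol ether of 16, (1R,7R,9R,10S) | C[Si](C)(C)C#CCC[C@@]1(O[Si](CC)(CC)CC)C=C(O[Si](C)(C)C(C)(C)C)[C@@H](C(C)C)C[C@@H](OC(=O)/C(C)=C\C)[C@]1(C)O[Si](CC)(CC)CC | intermediate
18 | 17 with a terminal but-3-yn-1-yl chain, (1R,7R,9R,10S) | C#CCC[C@@]1(O[Si](CC)(CC)CC)C=C(O[Si](C)(C)C(C)(C)C)[C@@H](C(C)C)C[C@@H](OC(=O)/C(C)=C\C)[C@]1(C)O[Si](CC)(CC)CC | intermediate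
19 | (1R,5R,7R,9R,10S)-6-oxo-1,10-bis[(triethylsilyl)oxy]guai-4(15)-en-9-yl (2Z)-2-methylbut-2-enoate (cis-fused, H-5 syn to the C1 oxygen) | C=C1CC[C@@]2(O[Si](CC)(CC)CC)[C@@H]1C(=O)[C@@H](C(C)C)C[C@@H](OC(=O)/C(C)=C\C)[C@]2(C)O[Si](CC)(CC)CC | intermediate
20 | potassium C5=C6 dienolate of 19 (not isolated) | C=C1CC[C@@]2(O[Si](CC)(CC)CC)C1=C([O-])[C@@H](C(C)C)C[C@@H](OC(=O)/C(C)=C\C)[C@]2(C)O[Si](CC)(CC)CC.[K+] | intermediate
21 | (1R,5S,7R,9R,10S)-6-oxo-1,10-bis[(triethylsilyl)oxy]guai-4(15)-en-9-yl (2Z)-2-methylbut-2-enoate (trans-fused, not isolated) | C=C1CC[C@@]2(O[Si](CC)(CC)CC)[C@H]1C(=O)[C@@H](C(C)C)C[C@@H](OC(=O)/C(C)=C\C)[C@]2(C)O[Si](CC)(CC)CC | intermediate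
22 | (1R,5S,7R,9R,10S)-1,10-dihydroxy-6-oxoguai-4(15)-en-9-yl (2Z)-2-methylbut-2-enoate | C=C1CC[C@@]2(O)[C@H]1C(=O)[C@@H](C(C)C)C[C@@H](OC(=O)/C(C)=C\C)[C@]2(C)O | target

Total step count: 14. Longest linear sequence: 14 steps, from (S)-carvone (1); the bromide 9 and angelic acid 13 enter as commercial components.

Steps most likely to fail

Step 14. The dienolate 20 may be protonated from the wrong face, returning the cis-fused ketone, or may lose silanolate from C1 by E1cB elimination. The fallback replaces kinetic by thermodynamic control. It sets out from 19, which is equilibrated with catalytic DBU in CH2Cl2 at 0 °C → rt; this exchanges only H-5 and is stopped before the exocyclic alkene moves into conjugation. The trans-fused ketone 21, expected to be favoured as in other bicyclo[5.3.0]decan-2-ones, is separated and recovered 19 is recycled. The fallback returns at 21, which is desilylated with HF·pyridine as in step 14. No new compound is made.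

Step 8. The carboxylate may attack the wrong epoxide carbon, or the Lewis acid may trigger a semipinacol shift instead of opening at the neopentyl-like C9. The fallback introduces the C9 oxygen before the C1/C10 diol and uses no epoxide; it sets out from 11 and returns at 14. The secondary hydroxyl of 11 is silylated (tBuMe2SiCl, imidazole, DMF) to the C6 silyl ether F4. Babler–Dauben oxidative transposition of the tertiary allylic alcohol with pyridinium chlorochromate (C5H5NH[CrO3Cl]) gives the C9 enone F5, which makes the C1 configuration irrelevant. Corey–Bakshi–Shibata reduction [(S)-Me-CBS, BH3·SMe2] gives the allylic alcohol F6 with the C9 hydroxyl cis to the isopropyl group. OsO4/NMO dihydroxylates the C1=C10 alkene anti to that hydroxyl, the usual sense for osmylation of allylic alcohols, to give the triol F7. Yamaguchi esterification with angelic acid (2,4,6-trichlorobenzoyl chloride, Et3N, toluene, 80 °C) acylates the only secondary hydroxyl to give the angelate F8. HF·pyridine removes the C6 silyl ether and gives 14.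

Step 6. The Grignard reagent may add with poor facial selectivity and give the wrong C1 epimer. The fallback relays configuration through an epoxy ketone; it sets out from 8 and returns at 12, replacing steps 6 and 7. The hydroxyl of 8 is silylated (tBuMe2SiCl, imidazole) to the silyl ether F1. Weitz–Scheffer epoxidation of the remaining enone (H2O2, NaOH, MeOH, 0 °C), anti to the isopropyl group as with carvone, gives the epoxy ketone F2. The Grignard reagent 10 (with CeCl3, THF, −78 °C) adds anti to the epoxide oxygen and gives the epoxy alcohol F3, in which the C1 hydroxyl is cis to the epoxide. HF·pyridine/pyridine removes the C6 silyl ether and gives 12.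

Further compounds

F0 | step 14 | none | none
F1 | step 6 | (5R,6S)-6-[(tert-butyldimethylsilyl)oxy]-2-methyl-5-(propan-2-yl)cyclohept-2-en-1-one | O=C1C[C@H](O[Si](C)(C)C(C)(C)C)[C@@H](C(C)C)CC=C1C
F2 | step 6 | 9,10-epoxide of F1 (epoxide oxygen trans to isopropyl) | O=C1C[C@H](O[Si](C)(C)C(C)(C)C)[C@@H](C(C)C)C[C@@H]2O[C@]12C
F3 | step 6 | C6 tert-butyldimethylsilyl ether of 12 | C[Si](C)(C)C#CCC[C@@]1(O)C[C@H](O[Si](C)(C)C(C)(C)C)[C@@H](C(C)C)C[C@@H]2O[C@]12C
F4 | step 8 | C6 tert-butyldimethylsilyl ether of 11 | C[Si](C)(C)C#CCC[C@@]1(O)C[C@H](O[Si](C)(C)C(C)(C)C)[C@@H](C(C)C)CC=C1C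
F5 | step 8 | (6S,7R)-6-[(tert-butyldimethylsilyl)oxy]-10-methyl-7-(propan-2-yl)-1-[4-(trimethylsilyl)but-3-yn-1-yl]cyclohept-1(10)-en-9-one | C[Si](C)(C)C#CCCC1C[C@H](O[Si](C)(C)C(C)(C)C)[C@@H](C(C)C)CC(=O)C=1C
F6 | step 8 | (6S,7R,9R)-allylic alcohol from F5 (C9 hydroxyl cis to isopropyl) | C[Si](C)(C)C#CCCC1C[C@H](O[Si](C)(C)C(C)(C)C)[C@@H](C(C)C)C[C@@H](O)C=1C
F7 | step 8 | (1R,6S,7R,9R,10S)-1,9,10-triol C6 tert-butyldimethylsilyl ether | C[Si](C)(C)C#CCC[C@@]1(O)C[C@H](O[Si](C)(C)C(C)(C)C)[C@@H](C(C)C)C[C@@H](O)[C@]1(C)O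
F8 | step 8 | C6 tert-butyldimethylsilyl ether of 14 | C[Si](C)(C)C#CCC[C@@]1(O)C[C@H](O[Si](C)(C)C(C)(C)C)[C@@H](C(C)C)C[C@@H](OC(=O)/C(C)=C\C)[C@]1(C)O
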